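**Plan**

1. Ring labels: ring B = 2‑hydroxy‑4,5‑dimethoxyphenyl; rings A/C = benzo and pyran rings of the upper chroman; ring D = central arene; rings A′/C′ = benzo and pyran rings of the lower chroman.
2. Retrosynthetic cuts, in order: phenol protecting groups; O1–C2 of ring C (Mitsunobu); C3–C4 and the lactone C–O of a dihydrocoumarin (ortho‑quinone methide annulation); C4–C4a of the upper unit (aryllithium onto a ring‑D aldehyde); O1–C2 of ring C′ (phenoxide on a mesylate); C2–C3 of ring C′ (one‑carbon homologation at boron); and finally C3–ring D together with C4–C4a of ring C′ (conjunctive coupling on vinylboron).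
3. Enabling feature: C3 of ring C′ is a methine bonded to ring D, to the C4 methylene that leads into ring A′, and to the C2 oxymethylene. This is a 1,2‑diarylethyl unit with a one‑carbon oxygenated branch, which is what a vinylboronate gives when an aryl group migrates to the boron‑bearing carbon and a second aryl is delivered to the terminus; the boron marks where C2 is attached.
4. Forward order: the ArD–CH(B)–CH2–ArA′ chain is joined first, ring C′ is closed, ring A is added to the unmasked ring‑D aldehyde, the lactone precursor of ring C is formed by [4+2] annulation, ring C is closed last, then deprotection.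
5. Stereochemistry: C3 of ring C′ (R) from the chiral diphosphine on palladium in the conjunctive coupling, retained through the boron homologation; C4 of ring C (S) from the chiral isothiourea in the annulation; C3 of ring C (R) by base equilibration to the 3,4‑trans lactone.

Key step: step 8

Remark: rotation about the C4–ring D bond is taken as free, so no axial descriptor is assigned; the sense of induction of the diphosphine (step 8) and of (S)‑benzotetramisole (step 18) is assigned from the accepted models, and the antipodal ligand or catalyst would be used if either proved opposite.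

**Route**

Step 1
Reactants: 1 5‑bromoresorcinol
Product: 2 2‑bromo‑4,6‑dihydroxybenzaldehyde
Conditions: POCl3, DMF, MeCN, 0 °C → rt; then H2O, 50 °C
Reagents that add atoms: N,N‑dimethylformamide, CN(C)C=O; water, O
Why: Vilsmeier–Haack formylation of a resorcinol should go para to one hydroxyl and ortho to the other, next to bromine and not between the two hydroxyls, as it does for other 5‑substituted resorcinols.

Step 2
Reactants: 2 2‑bromo‑4,6‑dihydroxybenzaldehyde
Product: 3 4‑(benzyloxy)‑2‑bromo‑6‑hydroxybenzaldehyde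
Conditions: BnBr (1.05 equiv), NaHCO3, KI (cat.), MeCN, 60 °C
Reagents that add atoms: benzyl bromide, BrCc1ccccc1
Why: Williamson etherification under bicarbonate should be selective for the 4‑hydroxyl, which is para to the formyl group, more acidic and not hydrogen‑bonded to it.

Step 3
Reactants: 3 4‑(benzyloxy)‑2‑bromo‑6‑hydroxybenzaldehyde
Product: 4 4‑(benzyloxy)‑2‑bromo‑6‑methoxybenzaldehyde
Conditions: MeI, K2CO3, DMF, 40 °C
Reagents that add atoms: iodomethane, CI
Why: Williamson O‑methylation of the remaining chelated phenol proceeds with carbonate in a dipolar aprotic solvent.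

Step 4
Reactants: 4 4‑(benzyloxy)‑2‑bromo‑6‑methoxybenzaldehyde
Product: 5 5‑(benzyloxy)‑1‑bromo‑2‑(dimethoxymethyl)‑3‑methoxybenzene
Conditions: HC(OMe)3, TsOH·H2O (cat.), MeOH, 50 °C; Et3N quench
Reagents that add atoms: trimethyl orthoformate, COC(OC)OC
Why: Acid‑catalysed acetalisation driven by the orthoformate masks the aldehyde so that the bromide can be lithiated.

Step 5
Reactants: 6 4‑(benzyloxy)‑2‑hydroxybenzaldehyde
Product: 7 4‑(benzyloxy)‑2‑(methoxymethoxy)benzaldehyde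
Conditions: MOMCl, i‑Pr2NEt, CH2Cl2, 0 °C → rt
Reagents that add atoms: chloromethyl methyl ether, COCCl
Why: O‑alkylation of the phenol gives the MOM acetal, which is stable to base, peracid and organometallics and does not migrate between neighbouring oxygens.

Step 6
Reactants: 7 4‑(benzyloxy)‑2‑(methoxymethoxy)benzaldehyde
Product: 9 4‑(benzyloxy)‑2‑(methoxymethoxy)phenol, via aryl formate 8 (not isolated)
Conditions: mCPBA, CH2Cl2, 0 °C → rt; then K2CO3 (cat.), MeOH, rt
Reagents that add atoms: 3‑chloroperbenzoic acid, OOC(=O)c1cccc(Cl)c1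
Why: In this Dakin‑type Baeyer–Villiger oxidation the electron‑rich aryl group migrates to oxygen, and methanolysis of the formate frees the phenol.

Step 7
Reactants: 9 4‑(benzyloxy)‑2‑(methoxymethoxy)phenol
Product: 10 4‑(benzyloxy)‑2‑(methoxymethoxy)phenyl trifluoromethanesulfonate
Conditions: PhNTf2, Et3N, DMAP (cat.), CH2Cl2, rt
Reagents that add atoms: N‑phenylbis(trifluoromethanesulfonimide), O=S(=O)(N(c1ccccc1)S(=O)(=O)C(F)(F)F)C(F)(F)F
Why: Sulfonylation of the phenoxide with the mild triflimide reagent gives the aryl triflate without touching the MOM acetal.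

Step 8
Reactants: 5 5‑(benzyloxy)‑1‑bromo‑2‑(dimethoxymethyl)‑3‑methoxybenzene; 11 vinylboronic acid pinacol ester; 10 4‑(benzyloxy)‑2‑(methoxymethoxy)phenyl trifluoromethanesulfonate
Product: 14 (R)‑1,2‑diarylethyl pinacol boronate, via aryllithium 12 (not isolated), via lithium vinylborate 13 (not isolated)
Conditions: t‑BuLi (2.0 equiv), Et2O, −78 °C; 11, −78 °C → rt; solvent changed to THF; KOTf (2 equiv), Pd(OAc)2 (3 mol%), (Sp,Sp)‑1,1′‑bis[bis(4‑methoxy‑3,5‑dimethylphenyl)phosphino]‑2,2′‑bis[(R)‑α‑(dimethylamino)benzyl]ferrocene (3.6 mol%), 10 (1.1 equiv), 60 °C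
Reagents that add atoms: none
Why: Bromine–lithium exchange gives aryllithium 12, which adds to the boron of 11 to form the four‑coordinate borate 13; zerovalent palladium inserts into the C–O bond of triflate 10 to give a cationic divalent arylpalladium species that binds the vinyl group and triggers a 1,2‑shift of the ring‑D aryl from boron to the adjacent carbon anti to palladium, and reductive elimination then forms the CH2–ring A′ bond. The closest known reaction type is the enantioselective palladium‑catalysed conjunctive cross‑coupling of vinylboron ate complexes with aryl triflates in which an aryl group migrates from boron. No ring is closed; two skeletal bonds (C3–ring D and C4–C4a of the future ring C′) and one stereocentre are formed. The stereocentre at the boron‑bearing carbon is controlled by the chiral ferrocenyl diphosphine, which selects the enantioface of the coordinated vinyl group, and the (Sp,Sp) ligand is expected to give the (R) boronate. The step needs the metallate shift to outrun direct transfer of aryl or vinyl from boron to palladium and β‑hydride elimination; this is secured by the triflate leaving group with KOTf removing bromide (keeping palladium cationic), by the chelating diphosphine that leaves no open site for transmetalation, and by the pinacol ester. The regiochemistry (migrating aryl to the boron‑bearing carbon, electrophile to the terminus) follows from the mechanism.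

Step 9
Reactants: 14 (R)‑1,2‑diarylethyl pinacol boronate
Product: 17 (2R)‑2‑[5‑(benzyloxy)‑2‑(dimethoxymethyl)‑3‑methoxyphenyl]‑3‑[4‑(benzyloxy)‑2‑(methoxymethoxy)phenyl]propan‑1‑ol, via chloromethyl borate 15 (not isolated), via homologated boronic ester 16 (not isolated)
Conditions: BrCH2Cl (3 equiv), n‑BuLi (2.5 equiv), THF, −78 °C → rt; then NaOH (aq), H2O2, 0 °C → rt
Reagents that add atoms: bromochloromethane, ClCBr; hydrogen peroxide, OO
Why: In this Matteson homologation chloromethyllithium made in the flask adds to boron and the secondary benzylic carbon migrates with retention, displacing chloride, and the new primary C–B bond is then oxidised with retention, so the stereocentre is carried over unchanged.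

Step 10
Reactants: 17 (2R)‑primary alcohol
Product: 18 (2R)‑2‑[5‑(benzyloxy)‑2‑(dimethoxymethyl)‑3‑methoxyphenyl]‑3‑[4‑(benzyloxy)‑2‑(methoxymethoxy)phenyl]propyl methanesulfonate
Conditions: MsCl, Et3N, CH2Cl2, 0 °C
Reagents that add atoms: methanesulfonyl chloride, CS(=O)(=O)Cl
Why: Sulfonylation turns the primary hydroxyl into a leaving group before the aldehyde is unmasked, so that no lactol can form between the free alcohol and the ortho‑formyl group.

Step 11
Reactants: 18 (2R)‑mesylate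
Product: 20 4‑(benzyloxy)‑2‑[(3R)‑7‑(benzyloxy)‑3,4‑dihydro‑2H‑chromen‑3‑yl]‑6‑methoxybenzaldehyde, via phenol aldehyde mesylate 19 (not isolated)
Conditions: 2 M HCl (aq), THF–MeOH, rt → 45 °C; concentrate; then K2CO3, DMF, 50 °C
Reagents that add atoms: water, O
Why: Acid hydrolysis removes the MOM group and the dimethyl acetal, and the phenoxide then closes ring C′ by intramolecular Williamson etherification (6‑exo‑tet SN2 at the primary carbon), which does not touch the stereocentre.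

Step 12
Reactants: 21 4‑bromoresorcinol
Product: 22 2‑bromo‑5‑[(triisopropylsilyl)oxy]phenol
Conditions: i‑Pr3SiCl (1.05 equiv), imidazole, CH2Cl2–DMF, 0 °C
Reagents that add atoms: chlorotriisopropylsilane, CC(C)[Si](Cl)(C(C)C)C(C)C
Why: Silylation with a bulky chlorosilane is governed by sterics and should occur at the hydroxyl para to bromine, leaving the hindered ortho hydroxyl free.

Step 13
Reactants: 22 2‑bromo‑5‑[(triisopropylsilyl)oxy]phenol; 20 ring‑D aldehyde carrying the lower chroman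
Product: 24 ortho‑hydroxybenzhydrol (both carbinol epimers), via dilithiated phenol 23 (not isolated)
Conditions: 22 (2 equiv), n‑BuLi (4.1 equiv), Et2O, 0 °C → rt; then 20, THF, −78 °C → rt; aq. NH4Cl
Reagents that add atoms: none
Why: Deprotonation followed by bromine–lithium exchange gives an ortho‑lithiated phenoxide whose 1,2‑addition to the aldehyde gives the ortho‑hydroxybenzhydrol directly; the new carbinol centre forms as a mixture and is erased in step 18.

Step 14
Reactants: 24 ortho‑hydroxybenzhydrol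
Product: 25 ortho‑hydroxybenzhydryl p‑tolyl sulfone (both epimers)
Conditions: TolSO2Na (3 equiv), HCO2H, CH2Cl2, rt
Reagents that add atoms: sodium 4‑methylbenzenesulfinate, [Na+].Cc1ccc(cc1)S(=O)[O-]
Why: SN1 substitution through the strongly stabilised benzhydryl cation (the protonated quinone methide) with S‑attack of the sulfinate should give a storable sulfone from which base releases the quinone methide.

Step 15
Reactants: 26 2‑hydroxy‑4,5‑dimethoxybenzaldehyde
Product: 27 2‑(benzyloxy)‑4,5‑dimethoxybenzaldehyde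
Conditions: BnBr, K2CO3, DMF, rt
Reagents that add atoms: benzyl bromide, BrCc1ccccc1
Why: Williamson etherification protects the future ring‑B phenol as a benzyl ether.

Step 16
Reactants: 27 2‑(benzyloxy)‑4,5‑dimethoxybenzaldehyde
Product: 28 [2‑(benzyloxy)‑4,5‑dimethoxyphenyl]acetonitrile
Conditions: TosMIC, t‑BuOK, DME, −35 °C → rt; then MeOH, reflux
Reagents that add atoms: p‑toluenesulfonylmethyl isocyanide, Cc1ccc(cc1)S(=O)(=O)C[N+]#[C-]
Why: The van Leusen reductive cyanation converts an aromatic aldehyde into the one‑carbon‑homologated nitrile in a single operation.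

Step 17
Reactants: 28 [2‑(benzyloxy)‑4,5‑dimethoxyphenyl]acetonitrile
Product: 29 [2‑(benzyloxy)‑4,5‑dimethoxyphenyl]acetic acid
Conditions: KOH, EtOH–H2O, reflux; then HCl (aq) to pH 2
Reagents that add atoms: potassium hydroxide, [K+].[OH-]; water, O
Why: Basic nitrile hydrolysis gives the arylacetic acid and leaves the benzyl and methyl ethers intact.

Step 18
Reactants: 25 ortho‑hydroxybenzhydryl p‑tolyl sulfone; 29 [2‑(benzyloxy)‑4,5‑dimethoxyphenyl]acetic acid
Product: 33 (3R,4S)‑trans‑3,4‑diaryl‑3,4‑dihydrocoumarin, via pivalic mixed anhydride 30 (not isolated), via ortho‑quinone methide 31 (not isolated), via cis‑(3S,4S)‑lactone 32 (not isolated)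
Conditions: 29 (1.5 equiv), t‑BuCOCl, i‑Pr2NEt, CH2Cl2, 0 °C; then 25, (S)‑benzotetramisole (10 mol%), i‑Pr2NEt, −20 °C → rt; then DBU, rt
Reagents that add atoms: none
Why: In this isothiourea‑catalysed Michael addition–lactonisation (formal [4+2], a reaction type known to give cis‑3,4‑dihydrocoumarins) the mixed anhydride acylates the catalyst, the derived (Z)‑ammonium enolate, held by the O···S contact, adds through its face anti to the catalyst phenyl to the quinone methide released from the sulfone, which should set C4 as S; the phenoxide then lactonises and releases the catalyst, and DBU epimerises the acidic C3 to the more stable 3,4‑trans lactone (3R).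

Step 19
Reactants: 33 (3R,4S)‑trans‑lactone
Product: 34 (2R,3S)‑phenol primary alcohol
Conditions: LiAlH4, THF, 0 °C; aqueous work‑up
Reagents that add atoms: none
Why: Hydride reduction of the aryl lactone gives the primary alcohol and frees the ring‑A phenol; the stereocentres are untouched and C3 is already in its thermodynamic arrangement.

Step 20
Reactants: 34 (2R,3S)‑phenol primary alcohol
Product: 35 fully protected (3R,4S,3′R) bis‑isoflavan
Conditions: PPh3, DIAD, THF, 0 °C → rt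
Reagents that add atoms: none
Why: Mitsunobu etherification closes ring C by attack of the only free phenol on the activated primary carbon (6‑exo‑tet), with no stereocentre involved.

Step 21
Reactants: 35 fully protected bis‑isoflavan
Product: 36 tris(benzyl) ether with free ring‑A phenol
Conditions: Bu4NF, AcOH, THF, 0 °C → rt
Reagents that add atoms: none
Why: Fluoride cleaves the aryl silyl ether, and the acetic acid buffer keeps the phenol protonated.

Step 22
Reactants: 36 tris(benzyl) ether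
Product: 37 CNP0266829.1
Conditions: H2 (1 atm), 10% Pd/C, EtOAc–MeOH, rt
Reagents that add atoms: none
Why: Hydrogenolysis removes the three benzyl ethers; neither chroman contains a benzylic C–O bond, so the skeleton and the three stereocentres are unaffected.

**Compound list**

1 | 5‑bromobenzene‑1,3‑diol (5‑bromoresorcinol) | Oc1cc(O)cc(Br)c1 | starting material
2 | 2‑bromo‑4,6‑dihydroxybenzaldehyde | O=Cc1c(O)cc(O)cc1Br | intermediate
3 | 4‑(benzyloxy)‑2‑bromo‑6‑hydroxybenzaldehyde | O=Cc1c(O)cc(OCc2ccccc2)cc1Br | intermediate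
4 | 4‑(benzyloxy)‑2‑bromo‑6‑methoxybenzaldehyde | COc1cc(OCc2ccccc2)cc(Br)c1C=O | intermediate
5 | 5‑(benzyloxy)‑1‑bromo‑2‑(dimethoxymethyl)‑3‑methoxybenzene | COC(OC)c1c(OC)cc(OCc2ccccc2)cc1Br | intermediate
6 | 4‑(benzyloxy)‑2‑hydroxybenzaldehyde | O=Cc1ccc(OCc2ccccc2)cc1O | starting material
7 | 4‑(benzyloxy)‑2‑(methoxymethoxy)benzaldehyde | COCOc1cc(OCc2ccccc2)ccc1C=O | intermediate
8 | 4‑(benzyloxy)‑2‑(methoxymethoxy)phenyl formate (formed in the flask) | COCOc1cc(OCc2ccccc2)ccc1OC=O | intermediate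
9 | 4‑(benzyloxy)‑2‑(methoxymethoxy)phenol | COCOc1cc(OCc2ccccc2)ccc1O | intermediate
10 | 4‑(benzyloxy)‑2‑(methoxymethoxy)phenyl trifluoromethanesulfonate | COCOc1cc(OCc2ccccc2)ccc1OS(=O)(=O)C(F)(F)F | intermediate
11 | 2‑ethenyl‑4,4,5,5‑tetramethyl‑1,3,2‑dioxaborolane (vinylboronic acid pinacol ester) | C=CB1OC(C)(C)C(C)(C)O1 | starting material
12 | [5‑(benzyloxy)‑2‑(dimethoxymethyl)‑3‑methoxyphenyl]lithium (formed in the flask) | [Li]c1cc(OCc2ccccc2)cc(OC)c1C(OC)OC | intermediate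
13 | lithium [5‑(benzyloxy)‑2‑(dimethoxymethyl)‑3‑methoxyphenyl](ethenyl)(pinacolato)borate (formed in the flask) | [Li+].C=C[B-]1(c2cc(OCc3ccccc3)cc(OC)c2C(OC)OC)OC(C)(C)C(C)(C)O1 | intermediate
14 | 2‑{(1R)‑1‑[5‑(benzyloxy)‑2‑(dimethoxymethyl)‑3‑methoxyphenyl]‑2‑[4‑(benzyloxy)‑2‑(methoxymethoxy)phenyl]ethyl}‑4,4,5,5‑tetramethyl‑1,3,2‑dioxaborolane | COC(OC)c1c(OC)cc(OCc2ccccc2)cc1[C@@H](Cc1ccc(OCc2ccccc2)cc1OCOC)B1OC(C)(C)C(C)(C)O1 | intermediate
15 | lithium (chloromethyl){(1R)‑1‑[5‑(benzyloxy)‑2‑(dimethoxymethyl)‑3‑methoxyphenyl]‑2‑[4‑(benzyloxy)‑2‑(methoxymethoxy)phenyl]ethyl}(pinacolato)borate (formed in the flask) | [Li+].COC(OC)c1c(OC)cc(OCc2ccccc2)cc1[C@@H](Cc1ccc(OCc2ccccc2)cc1OCOC)[B-]1(CCl)OC(C)(C)C(C)(C)O1 | intermediate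
16 | 2‑{(2R)‑2‑[5‑(benzyloxy)‑2‑(dimethoxymethyl)‑3‑methoxyphenyl]‑3‑[4‑(benzyloxy)‑2‑(methoxymethoxy)phenyl]propyl}‑4,4,5,5‑tetramethyl‑1,3,2‑dioxaborolane (formed in the flask) | COC(OC)c1c(OC)cc(OCc2ccccc2)cc1[C@@H](Cc1ccc(OCc2ccccc2)cc1OCOC)CB1OC(C)(C)C(C)(C)O1 | intermediate
17 | (2R)‑2‑[5‑(benzyloxy)‑2‑(dimethoxymethyl)‑3‑methoxyphenyl]‑3‑[4‑(benzyloxy)‑2‑(methoxymethoxy)phenyl]propan‑1‑ol | COC(OC)c1c(OC)cc(OCc2ccccc2)cc1[C@@H](Cc1ccc(OCc2ccccc2)cc1OCOC)CO | intermediate
18 | (2R)‑2‑[5‑(benzyloxy)‑2‑(dimethoxymethyl)‑3‑methoxyphenyl]‑3‑[4‑(benzyloxy)‑2‑(methoxymethoxy)phenyl]propyl methanesulfonate | COC(OC)c1c(OC)cc(OCc2ccccc2)cc1[C@@H](Cc1ccc(OCc2ccccc2)cc1OCOC)COS(C)(=O)=O | intermediate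
19 | (2R)‑2‑[5‑(benzyloxy)‑2‑formyl‑3‑methoxyphenyl]‑3‑[4‑(benzyloxy)‑2‑hydroxyphenyl]propyl methanesulfonate (formed in the flask) | O=Cc1c(OC)cc(OCc2ccccc2)cc1[C@@H](Cc1ccc(OCc2ccccc2)cc1O)COS(C)(=O)=O | intermediate
20 | 4‑(benzyloxy)‑2‑[(3R)‑7‑(benzyloxy)‑3,4‑dihydro‑2H‑chromen‑3‑yl]‑6‑methoxybenzaldehyde | COc1cc(OCc2ccccc2)cc([C@@H]2COc3cc(OCc4ccccc4)ccc3C2)c1C=O | intermediate
21 | 4‑bromobenzene‑1,3‑diol (4‑bromoresorcinol) | Oc1ccc(Br)c(O)c1 | starting material
22 | 2‑bromo‑5‑[(triisopropylsilyl)oxy]phenol | Oc1cc(O[Si](C(C)C)(C(C)C)C(C)C)ccc1Br | intermediate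
23 | lithium 2‑lithio‑5‑[(triisopropylsilyl)oxy]phenoxide (formed in the flask) | [Li]Oc1cc(O[Si](C(C)C)(C(C)C)C(C)C)ccc1[Li] | intermediate
24 | 2‑[{4‑(benzyloxy)‑2‑[(3R)‑7‑(benzyloxy)‑3,4‑dihydro‑2H‑chromen‑3‑yl]‑6‑methoxyphenyl}(hydroxy)methyl]‑5‑[(triisopropylsilyl)oxy]phenol (both carbinol epimers) | COc1cc(OCc2ccccc2)cc([C@@H]2COc3cc(OCc4ccccc4)ccc3C2)c1C(O)c1ccc(O[Si](C(C)C)(C(C)C)C(C)C)cc1O | intermediate
25 | 2‑[{4‑(benzyloxy)‑2‑[(3R)‑7‑(benzyloxy)‑3,4‑dihydro‑2H‑chromen‑3‑yl]‑6‑methoxyphenyl}(4‑methylbenzenesulfonyl)methyl]‑5‑[(triisopropylsilyl)oxy]phenol (both epimers at the sulfonyl‑bearing carbon) | COc1cc(OCc2ccccc2)cc([C@@H]2COc3cc(OCc4ccccc4)ccc3C2)c1C(c1ccc(O[Si](C(C)C)(C(C)C)C(C)C)cc1O)S(=O)(=O)c1ccc(C)cc1 | intermediate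
26 | 2‑hydroxy‑4,5‑dimethoxybenzaldehyde | COc1cc(O)c(C=O)cc1OC | starting material
27 | 2‑(benzyloxy)‑4,5‑dimethoxybenzaldehyde | COc1cc(OCc2ccccc2)c(C=O)cc1OC | intermediate
28 | [2‑(benzyloxy)‑4,5‑dimethoxyphenyl]acetonitrile | COc1cc(OCc2ccccc2)c(CC#N)cc1OC | intermediate
29 | [2‑(benzyloxy)‑4,5‑dimethoxyphenyl]acetic acid | COc1cc(OCc2ccccc2)c(CC(=O)O)cc1OC | intermediate
30 | [2‑(benzyloxy)‑4,5‑dimethoxyphenyl]acetic 2,2‑dimethylpropanoic anhydride (formed in the flask) | COc1cc(OCc2ccccc2)c(CC(=O)OC(=O)C(C)(C)C)cc1OC | intermediate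
31 | 6‑({4‑(benzyloxy)‑2‑[(3R)‑7‑(benzyloxy)‑3,4‑dihydro‑2H‑chromen‑3‑yl]‑6‑methoxyphenyl}methylidene)‑3‑[(triisopropylsilyl)oxy]cyclohexa‑2,4‑dien‑1‑one (formed in the flask; alkene geometry not defined) | COc1cc(OCc2ccccc2)cc([C@@H]2COc3cc(OCc4ccccc4)ccc3C2)c1C=C1C=CC(O[Si](C(C)C)(C(C)C)C(C)C)=CC1=O | intermediate
32 | (3S,4S)‑4‑{4‑(benzyloxy)‑2‑[(3R)‑7‑(benzyloxy)‑3,4‑dihydro‑2H‑chromen‑3‑yl]‑6‑methoxyphenyl}‑3‑[2‑(benzyloxy)‑4,5‑dimethoxyphenyl]‑7‑[(triisopropylsilyl)oxy]‑3,4‑dihydro‑2H‑chromen‑2‑one (3,4‑cis; formed in the flask) | COc1cc(OCc2ccccc2)c([C@H]2C(=O)Oc3cc(O[Si](C(C)C)(C(C)C)C(C)C)ccc3[C@H]2c2c(OC)cc(OCc3ccccc3)cc2[C@@H]2COc3cc(OCc4ccccc4)ccc3C2)cc1OC | intermediate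
33 | (3R,4S)‑4‑{4‑(benzyloxy)‑2‑[(3R)‑7‑(benzyloxy)‑3,4‑dihydro‑2H‑chromen‑3‑yl]‑6‑methoxyphenyl}‑3‑[2‑(benzyloxy)‑4,5‑dimethoxyphenyl]‑7‑[(triisopropylsilyl)oxy]‑3,4‑dihydro‑2H‑chromen‑2‑one (3,4‑trans) | COc1cc(OCc2ccccc2)c([C@@H]2C(=O)Oc3cc(O[Si](C(C)C)(C(C)C)C(C)C)ccc3[C@H]2c2c(OC)cc(OCc3ccccc3)cc2[C@@H]2COc3cc(OCc4ccccc4)ccc3C2)cc1OC | intermediate
34 | (2R,3S)‑2‑[2‑(benzyloxy)‑4,5‑dimethoxyphenyl]‑3‑{4‑(benzyloxy)‑2‑[(3R)‑7‑(benzyloxy)‑3,4‑dihydro‑2H‑chromen‑3‑yl]‑6‑methoxyphenyl}‑3‑{2‑hydroxy‑4‑[(triisopropylsilyl)oxy]phenyl}propan‑1‑ol | COc1cc(OCc2ccccc2)c([C@@H]([C@@H](c2ccc(O[Si](C(C)C)(C(C)C)C(C)C)cc2O)c2c(OC)cc(OCc3ccccc3)cc2[C@@H]2COc3cc(OCc4ccccc4)ccc3C2)CO)cc1OC | intermediate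
35 | {[(3R,4S)‑4‑{4‑(benzyloxy)‑2‑[(3R)‑7‑(benzyloxy)‑3,4‑dihydro‑2H‑chromen‑3‑yl]‑6‑methoxyphenyl}‑3‑[2‑(benzyloxy)‑4,5‑dimethoxyphenyl]‑3,4‑dihydro‑2H‑chromen‑7‑yl]oxy}tri(propan‑2‑yl)silane | COc1cc(OCc2ccccc2)c([C@@H]2COc3cc(O[Si](C(C)C)(C(C)C)C(C)C)ccc3[C@H]2c2c(OC)cc(OCc3ccccc3)cc2[C@@H]2COc3cc(OCc4ccccc4)ccc3C2)cc1OC | intermediate
36 | (3R,4S)‑4‑{4‑(benzyloxy)‑2‑[(3R)‑7‑(benzyloxy)‑3,4‑dihydro‑2H‑chromen‑3‑yl]‑6‑methoxyphenyl}‑3‑[2‑(benzyloxy)‑4,5‑dimethoxyphenyl]‑3,4‑dihydro‑2H‑chromen‑7‑ol | COc1cc(OCc2ccccc2)c([C@@H]2COc3cc(O)ccc3[C@H]2c2c(OC)cc(OCc3ccccc3)cc2[C@@H]2COc3cc(OCc4ccccc4)ccc3C2)cc1OC | intermediate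
37 | (3R,4S)‑3‑(2‑hydroxy‑4,5‑dimethoxyphenyl)‑4‑{4‑hydroxy‑2‑[(3R)‑7‑hydroxy‑3,4‑dihydro‑2H‑chromen‑3‑yl]‑6‑methoxyphenyl}‑3,4‑dihydro‑2H‑chromen‑7‑ol (CNP0266829.1) | COc1cc(O)c([C@@H]2COc3cc(O)ccc3[C@H]2c2c(OC)cc(O)cc2[C@@H]2COc3cc(O)ccc3C2)cc1OC | target

**Step count and risks**

Total step count: 22. Longest linear sequence: 15 steps (steps 1–4, 8–11, 13, 14, 18–22).

Step 8. The ring‑D aryl sits next to the bulky acetal and may migrate too slowly. Direct transfer of aryl or vinyl from boron to palladium, protodeboronation, or weak discrimination between the faces of the vinyl group would then take over. The fallback sets out from 5 and 7 and comes back at 14; it builds the same boronate by sparteine‑mediated lithiation–borylation instead of palladium catalysis. Bromide 5 is lithiated (t‑BuLi, Et2O, −78 °C) and quenched with 2‑isopropoxy‑4,4,5,5‑tetramethyl‑1,3,2‑dioxaborolane to give 2‑[5‑(benzyloxy)‑2‑(dimethoxymethyl)‑3‑methoxyphenyl]‑4,4,5,5‑tetramethyl‑1,3,2‑dioxaborolane F1. Aldehyde 7 is methylenated (MePPh3Br, t‑BuOK, THF) to 4‑(benzyloxy)‑1‑ethenyl‑2‑(methoxymethoxy)benzene F2, hydroborated and oxidised (9‑BBN; NaOH, H2O2) to 2‑[4‑(benzyloxy)‑2‑(methoxymethoxy)phenyl]ethan‑1‑ol F3, and carbamoylated (i‑Pr2NCOCl, Et3N, toluene, reflux) to 2‑[4‑(benzyloxy)‑2‑(methoxymethoxy)phenyl]ethyl N,N‑diisopropylcarbamate F4. Deprotonation with s‑BuLi and (−)‑sparteine (Et2O, −78 °C) should give the configurationally stable (1S)‑1‑lithio‑2‑[4‑(benzyloxy)‑2‑(methoxymethoxy)phenyl]ethyl N,N‑diisopropylcarbamate F5. This is borylated with retention by F1 to the lithium boronate complex F6. On warming with MgBr2·OEt2 the ring‑D aryl migrates from boron to carbon with inversion and expels the carbamate, which should give 14 with the (R) configuration.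

Step 18. The aryl group on the methide carbon carries two ortho substituents and is twisted out of plane. Conjugate addition may therefore be slow, facial and cis/trans selectivity may erode, and O‑acylation of the phenol of 25 may compete with release of the quinone methide. The fallback sets out from 25 and 29 and comes back at 33; it gives up catalyst control and separates the two upper‑ring diastereomers. Acid 29 is esterified (MeI, K2CO3, DMF) to methyl [2‑(benzyloxy)‑4,5‑dimethoxyphenyl]acetate F7. LiN(SiMe3)2 (THF, −78 °C) converts it into the lithium ester enolate F8, and a further equivalent of the base releases quinone methide 31 from 25. Conjugate addition, lactonisation with loss of methoxide on warming, and equilibration with DBU should give the two 3,4‑trans lactones: 33 and its (3S,4R)‑configured trans diastereomer F9. These differ in their relation to the fixed (R) centre of the lower chroman and are separated by preparative HPLC; 33 then re‑enters at step 19.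

Step 13. The dilithiated phenol is aggregated and sparingly soluble and may add too slowly to the electron‑rich aldehyde with two ortho substituents. Alkylation of the aryllithium by the butyl bromide formed in the exchange, or simple protonation, would then win. The fallback sets out from 22 and 20 and comes back at 24; it uses a protected, soluble monolithium reagent. Phenol 22 is allylated (allyl bromide, K2CO3, acetone) to [4‑bromo‑3‑(prop‑2‑en‑1‑yloxy)phenoxy]tri(propan‑2‑yl)silane F10. Bromine–lithium exchange (n‑BuLi, THF, −78 °C) gives {2‑(prop‑2‑en‑1‑yloxy)‑4‑[(triisopropylsilyl)oxy]phenyl}lithium F11, which is added to 20 at −78 °C to give the O‑allyl benzhydrol F12. Deallylation under neutral conditions (Pd(PPh3)4, morpholine, THF, rt) returns to 24.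

**Further compounds**

F1 | step 8 | 2‑[5‑(benzyloxy)‑2‑(dimethoxymethyl)‑3‑methoxyphenyl]‑4,4,5,5‑tetramethyl‑1,3,2‑dioxaborolane | COC(OC)c1c(OC)cc(OCc2ccccc2)cc1B1OC(C)(C)C(C)(C)O1
F2 | step 8 | 4‑(benzyloxy)‑1‑ethenyl‑2‑(methoxymethoxy)benzene | C=Cc1ccc(OCc2ccccc2)cc1OCOC
F3 | step 8 | 2‑[4‑(benzyloxy)‑2‑(methoxymethoxy)phenyl]ethan‑1‑ol | OCCc1ccc(OCc2ccccc2)cc1OCOC
F4 | step 8 | 2‑[4‑(benzyloxy)‑2‑(methoxymethoxy)phenyl]ethyl N,N‑diisopropylcarbamate | CC(C)N(C(C)C)C(=O)OCCc1ccc(OCc2ccccc2)cc1OCOC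
F5 | step 8 | (1S)‑1‑lithio‑2‑[4‑(benzyloxy)‑2‑(methoxymethoxy)phenyl]ethyl N,N‑diisopropylcarbamate | [Li][C@H](OC(=O)N(C(C)C)C(C)C)Cc1ccc(OCc2ccccc2)cc1OCOC
F6 | step 8 | lithium {(1S)‑1‑[(diisopropylcarbamoyl)oxy]‑2‑[4‑(benzyloxy)‑2‑(methoxymethoxy)phenyl]ethyl}[5‑(benzyloxy)‑2‑(dimethoxymethyl)‑3‑methoxyphenyl](pinacolato)borate | [Li+].COC(OC)c1c(OC)cc(OCc2ccccc2)cc1[B-]1([C@H](OC(=O)N(C(C)C)C(C)C)Cc2ccc(OCc3ccccc3)cc2OCOC)OC(C)(C)C(C)(C)O1
F7 | step 18 | methyl [2‑(benzyloxy)‑4,5‑dimethoxyphenyl]acetate | COC(=O)Cc1cc(OC)c(OC)cc1OCc1ccccc1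
F8 | step 18 | lithium enolate of methyl [2‑(benzyloxy)‑4,5‑dimethoxyphenyl]acetate | [Li]OC(OC)=Cc1cc(OC)c(OC)cc1OCc1ccccc1
F9 | step 18 | (3S,4R)‑4‑{4‑(benzyloxy)‑2‑[(3R)‑7‑(benzyloxy)‑3,4‑dihydro‑2H‑chromen‑3‑yl]‑6‑methoxyphenyl}‑3‑[2‑(benzyloxy)‑4,5‑dimethoxyphenyl]‑7‑[(triisopropylsilyl)oxy]‑3,4‑dihydro‑2H‑chromen‑2‑one | COc1cc(OCc2ccccc2)c([C@H]2C(=O)Oc3cc(O[Si](C(C)C)(C(C)C)C(C)C)ccc3[C@@H]2c2c(OC)cc(OCc3ccccc3)cc2[C@@H]2COc3cc(OCc4ccccc4)ccc3C2)cc1OC
F10 | step 13 | [4‑bromo‑3‑(prop‑2‑en‑1‑yloxy)phenoxy]tri(propan‑2‑yl)silane | C=CCOc1cc(O[Si](C(C)C)(C(C)C)C(C)C)ccc1Br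
F11 | step 13 | {2‑(prop‑2‑en‑1‑yloxy)‑4‑[(triisopropylsilyl)oxy]phenyl}lithium | [Li]c1ccc(O[Si](C(C)C)(C(C)C)C(C)C)cc1OCC=C
F12 | step 13 | {4‑(benzyloxy)‑2‑[(3R)‑7‑(benzyloxy)‑3,4‑dihydro‑2H‑chromen‑3‑yl]‑6‑methoxyphenyl}{2‑(prop‑2‑en‑1‑yloxy)‑4‑[(triisopropylsilyl)oxy]phenyl}methanol (both carbinol epimers) | COc1cc(OCc2ccccc2)cc([C@@H]2COc3cc(OCc4ccccc4)ccc3C2)c1C(O)c1ccc(O[Si](C(C)C)(C(C)C)C(C)C)cc1OCC=C
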